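(The runs stem from a simulated flask for an exercise, and the scatter is random.)

The epsilon run left something over: at its last reading, 120 min, J stood at 51% and D at 4%, so 45.0% of the D charged was in neither.

| flask | D | X | remark | time |
|---|---|---|---|---|
| epsilon | 0.063 M | 0.252 M | run made earlier |  |
| alpha | 0.063 M | 0.13 M | run made earlier |  |
| eta | 0.063 M | 0.19 M | run made earlier |  |
| Tuesday's | 0.063 M | 0.252 M | everything together at the start | 3.0 h |
| Monday's | 0.063 M (fed, over 2.0 h) | 0.252 M | all else is in the flask from the start; the feed brings no volume worth counting | 3.0 h |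
| Sunday's | 0.063 M | 0.252 M (fed, over 2.0 h) | all else is in the flask from the start; the feed brings no volume worth counting | 3.0 h |

epsilon run (percent of the D charged)

| time / min | J / % | D / % |
|---|---|---|
| 20.0 | 13 | 18 |
| 40.0 | 22 | 9 |
| 50.0 | 29 | 6 |
| 80.0 | 41 | 5 |
| 90.0 | 47 | 1 |
| 120 | 51 | 4 |

alpha run (percent of the D charged)

| time / h | J / % | D / % |
|---|---|---|
| 0.200 | 5 | 19 |
| 0.333 | 6 | 18 |
| 0.500 | 9 | 15 |
| 0.833 | 18 | 4 |
| 1.33 | 34 | 4 |
| 2.50 | 50 | 1 |

eta run (percent of the D charged)

| time / h | J / % | D / % |
|---|---|---|
| 0.200 | 3 | 17 |
| 0.333 | 8 | 17 |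
| 0.500 | 15 | 11 |
| 0.833 | 27 | 7 |
| 1.33 | 41 | 6 |
| 2.50 | 59 | 0 |

(standard deviation of a reading: 1.5 percentage points)

- a reading or a percentage of J counts all its forms, free or not

- which flask leads in amount of J, in percent of the D charged ("all alike" within 1.5 percentage points) (Tuesday's / Monday's / Sunday's / all alike)
- how much J is there at the end, in percent of the D charged: Tuesday's
- how much J is there at the end, in percent of the D charged: Monday's
- how much J is there at the end, in percent of the D charged: Sunday's

Was that part lost, or only waiting? The alpha run, with half the X, read J at 34% after 1.33 h, less than the 41% of the epsilon run at 80.0 min. So less X delayed J.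

How long does D last? In the epsilon run it read 18% at 20.0 min and 5% at 80.0 min, which reads as a half-life t_h of 32.5 min. In the alpha run D fell no slower, from 19% at 0.200 h to 4% at 0.833 h, so I reckoned the fall of D without regard to X. A feed of 2.0 h holds 3.69 such half-lives. That gives 7.72% as f, the unturned share: the part of a D charge present from the start not yet passed on when the feed ends.

Which flask keeps D away from J? In Sunday's flask, by that reckoning, nearly all of the D had passed on before the X feed ended. In Monday's flask, late D entered where earlier D had already made J. If the unread part is a selectivity loss, made where D meets J, the order is Sunday's, Tuesday's, Monday's. That was my reckoning, and it differs from the forecast.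

The forecast put Tuesday's ahead, with 65%, 53% and 55% for Tuesday's, Monday's and Sunday's, on the ground “Sunday's X starts low, which costs about half an hour of effective time plus some selectivity”.

Sunday's led, with J at 71.0%, against 59.0% in Tuesday's and 46.8% in Monday's.

    D → L (k = 0.0787 /min)
    X + L → J (k = 0.158 /M/min)
    E ⇌ J, rate k3*(cs3 - [J]) while solid is left; crystals form when [J] > cs3 (solubility = 26.0 mM, k = 0.456 /min)
    D ⇌ Q (K = 2.90, k = 0.644 /min)
    D + J → Z (k = 1.76 /M/min)

Z, the product of D + J, which counts double in these percentages, was lowest at the end in Sunday's flask, 24.8%, against 38.6% in Tuesday's and 40.3% in Monday's. At the end of Sunday's feed, 2.00 h, D and Q, the form D passes into and back from, together stood at 5.26%, less than f.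

The neighbour is Sunday's flask with 0.11 M of D. The charge of D does not enter my reckoning of f, so I reckoned f as 7.72% there too. That flask gave J 65.0%, less than Sunday's, with Z 29.7% and D 0.19% at the end.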